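**Strategy.** The target is cut at C3–C4 of the tetrahydrofuran ring (O1–C2–C3–C4–C5) and at the bond from the exocyclic carbinol carbon C7′ to its aryl group. Because C7′ hangs on C4 and the methyl sits on the adjacent C3, the core is a 1,6-enyne plus an aryl iodide: C5–C4–C7′ is a propargyl unit, and C3 with its methyl is a vinyl group. One palladium-catalysed operation adds the aryl to the alkyne, closes the ring onto the alkene and reduces the resulting CH2–Pd to the methyl. This gives an E-benzylidene whose hydroboration installs C4 and C7′. The precursor is the (S)-1-arylallyl propargyl ether 6.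

Key step: step 4

Remark (chemistry): atom labels are O1, C2 (aryl-bearing), C3 (methyl-bearing), C4, C5 (ring CH2) and C7′ (carbinol carbon); the lipase is assumed to show its usual preference for acylating the (R)-enantiomer of 1-arylallyl alcohols, so the (S)-alcohol is the one recovered.

**Route**

Step 1
Reactants: 1 veratraldehyde (3,4-dimethoxybenzaldehyde); 2 vinylmagnesium bromide
Product: 3 rac-1-(3,4-dimethoxyphenyl)prop-2-en-1-ol
Conditions: THF, −78 to 0 °C; then sat. aq NH4Cl
Reagents that add atoms: none
Why: Grignard 1,2-addition to the aldehyde gives the racemic allylic carbinol, and the buffered quench avoids acid-promoted 1,3-transposition of this electron-rich benzylic allylic alcohol.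

Step 2
Reactants: 3 rac-1-(3,4-dimethoxyphenyl)prop-2-en-1-ol
Product: 4 (S)-1-(3,4-dimethoxyphenyl)prop-2-en-1-ol
Conditions: immobilised Candida antarctica lipase B, vinyl acetate (3 equiv), MTBE, 30 °C, stopped just past half conversion; chromatography on Et3N-deactivated silica
Reagents that add atoms: none
Why: Lipase-catalysed kinetic resolution by transesterification, in which the Kazlauskas rule (aryl large, vinyl medium) predicts fast acetylation of the (R)-alcohol, so that (S)-4 should remain in high enantiomeric purity and carry the C2 configuration unchanged to the end.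

Step 3
Reactants: 4 (S)-1-(3,4-dimethoxyphenyl)prop-2-en-1-ol; 5 propargyl bromide (3-bromoprop-1-yne)
Product: 6 (S)-1,2-dimethoxy-4-[1-(prop-2-yn-1-yloxy)prop-2-en-1-yl]benzene
Conditions: NaH (1.2 equiv), THF, 0 °C; then 5 (1.3 equiv), Bu4NI (cat.), 0 °C to rt
Reagents that add atoms: none
Why: Williamson etherification (SN2 at the primary propargylic bromide) leaves the carbinol C–O bond untouched, so the S configuration is retained, and the low temperature avoids propargyl-to-allenyl isomerisation.

Step 4
Reactants: 6 (S)-1,2-dimethoxy-4-[1-(prop-2-yn-1-yloxy)prop-2-en-1-yl]benzene; 7 4-iodoveratrole (4-iodo-1,2-dimethoxybenzene)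
Product: 8 (2S,3S,4E)-4-[(3,4-dimethoxyphenyl)methylidene]-2-(3,4-dimethoxyphenyl)-3-methyloxolane (2,3-trans; benzylidene aryl cis to C3)
Conditions: 7 (1.5 equiv), Pd(OAc)2 (5 mol%), Bu4NCl (2 equiv), HCO2Na (3 equiv), DMF, 70 °C
Reagents that add atoms: none
Why: Proposed new method: 7 adds oxidatively to zerovalent palladium, the aryl–palladium bond adds syn across the terminal alkyne of 6 (aryl to C7′, palladium to C4), the C4–Pd bond inserts into the vinyl group (new C3–C4 bond), and formate exchange, loss of CO2 and C–H reductive elimination convert the CH2–Pd terminus into the C3 methyl. The closest known reaction types are the aryl-halide-initiated palladium cyclisation of 1,6-enynes, the formate-terminated reductive Heck reaction and the silane-terminated reductive enyne cyclisation; what is unproven is their merger on a primary alkylpalladium that still has a β-hydrogen (C3–H). The tetrahydrofuran ring O1–C2–C3–C4–C5 closes in the 5-exo-trig mode. The new stereocentre C3 is set by the C2 centre, whose aryl group lies pseudo-equatorial in the insertion transition state so that the CH2–Pd arm ends trans to it (2S,3S), and the E geometry follows from syn addition (aryl cis to palladium, hence cis to C3). The step needs aryl-to-terminus regiochemistry and alkyne-before-alkene chemoselectivity, both supplied by the unhindered terminal alkyne, and hydride capture faster than β-hydride loss, for which phosphine-free, chloride-saturated palladium (no free cis site) and excess formate are chosen. The neutral formate salt and the absence of copper or amine should keep the ionisable allylic benzylic ether and the alkynyl C–H bond untouched.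

Step 5
Reactants: 8 (2S,3S,4E)-4-[(3,4-dimethoxyphenyl)methylidene]-2-(3,4-dimethoxyphenyl)-3-methyloxolane
Product: 10 (R)-(3,4-dimethoxyphenyl)[(3R,4S,5S)-5-(3,4-dimethoxyphenyl)-4-methyloxolan-3-yl]methanol, via benzylic alkylborane 9 (not isolated)
Conditions: BH3·THF (2 equiv), THF, 0 °C to rt; then aq NaOH, 30% H2O2, 0 °C to rt
Reagents that add atoms: hydrogen peroxide, OO (hydroxyl oxygen at C7′); borane–tetrahydrofuran, B.C1CCOC1 (boron of intermediate 9, replaced in 10)
Why: Hydroboration–oxidation, in which borane adds syn across the trisubstituted E-alkene with boron at the less substituted benzylic C7′ and hydrogen at C4 from the face opposite the C3 methyl (pushed pseudo-axial by allylic 1,3-strain with the cis aryl), setting C4 (R, 3,4-cis) and C7′ (R) together, after which peroxide replaces boron by hydroxyl with retention.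

**Compound list**

1 | veratraldehyde (3,4-dimethoxybenzaldehyde) | COc1ccc(C=O)cc1OC | starting material
2 | vinylmagnesium bromide | C=C[Mg]Br | starting material
3 | rac-1-(3,4-dimethoxyphenyl)prop-2-en-1-ol | COc1ccc(C(O)C=C)cc1OC | intermediate
4 | (S)-1-(3,4-dimethoxyphenyl)prop-2-en-1-ol | COc1ccc([C@@H](O)C=C)cc1OC | intermediate
5 | propargyl bromide (3-bromoprop-1-yne) | C#CCBr | starting material
6 | (S)-1,2-dimethoxy-4-[1-(prop-2-yn-1-yloxy)prop-2-en-1-yl]benzene | COc1ccc([C@@H](OCC#C)C=C)cc1OC | intermediate
7 | 4-iodoveratrole (4-iodo-1,2-dimethoxybenzene) | COc1ccc(I)cc1OC | starting material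
8 | (2S,3S,4E)-4-[(3,4-dimethoxyphenyl)methylidene]-2-(3,4-dimethoxyphenyl)-3-methyloxolane | COc1ccc([C@H]2OC/C(=C/c3ccc(OC)c(OC)c3)[C@@H]2C)cc1OC | intermediate
9 | benzylic monoalkylborane from syn addition of H–B to 8 (BH2 on C7′, H on C4, both anti to the C3 methyl; drawn as RBH2) | COc1ccc([C@H]2OC[C@H]([C@@H](B)c3ccc(OC)c(OC)c3)[C@@H]2C)cc1OC | intermediate
10 | (R)-(3,4-dimethoxyphenyl)[(3R,4S,5S)-5-(3,4-dimethoxyphenyl)-4-methyloxolan-3-yl]methanol (CNP0269167.1) | COc1ccc([C@H]2OC[C@H]([C@@H](O)c3ccc(OC)c(OC)c3)[C@@H]2C)cc1OC | target

**Totals.** Total steps: 5. Longest linear sequence: 5 steps (1 → 3 → 4 → 6 → 8 → 10).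

**Steps most likely to fail**

1. Step 4 (Proposed new method). β-Hydride loss from the CH2–Pd intermediate may outrun formate capture and give an exocyclic diene. Premature reduction of the aryl–palladium species, or arylation of the alkynyl C–H bond, may also consume the partners. Fallback, setting out from 6 and rejoining at 10:
 - The established palladium-hydride reductive cyclisation of 1,6-enynes (Pd2(dba)3·CHCl3, AcOH, Et3SiH, toluene, rt) should give (2S,3S)-2-(3,4-dimethoxyphenyl)-3-methyl-4-methylideneoxolane F1 with the same trans control.
 - 9-BBN, then NaOH/H2O2, should add anti to the C3 methyl and give the 3,4-cis primary alcohol [(3S,4S,5S)-5-(3,4-dimethoxyphenyl)-4-methyloxolan-3-yl]methanol F2.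
 - Buffered Dess–Martin oxidation gives (3R,4S,5S)-5-(3,4-dimethoxyphenyl)-4-methyloxolane-3-carbaldehyde F3, used cold and at once to avoid C4 epimerisation.
 - 3,4-Dimethoxyphenylmagnesium bromide at −78 °C should add under Felkin–Anh control (aryl anti to the branched C3, the same sense as chelation through O1) and set C7′ as R, returning to the route at 10.

2. Step 5. Facial discrimination by the small borane may be insufficient, because the C2 aryl, pseudo-axial when the C3 methyl is, partly shields the opposite face. Some boron may also be placed at C4. Fallback, setting out from 8 and rejoining at 10: switch from substrate control to reagent control with monoisopinocampheylborane prepared from (+)-α-pinene (IpcBH2, THF, −25 °C). By analogy with simple trisubstituted alkenes, its face preference is expected to coincide with attack anti to the C3 methyl. This should give the isopinocampheyl(alkyl)borane adduct across C4=C7′ of 8 (boron on C7′) F4, and NaOH/H2O2 then returns to the route at 10.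

3. Step 2. Enantiomer discrimination by the enzyme may be incomplete on this dimethoxyaryl substrate, or the carbinol may partly ionise during handling, lowering the enantiomeric purity that every later stereocentre depends on. Fallback, setting out from 3 and rejoining at 4: Sharpless kinetic resolution (Ti(OiPr)4, L-(+)-diisopropyl tartrate, t-BuOOH, 4 Å molecular sieves, CH2Cl2, −20 °C) should epoxidise the (R)-enantiomer faster and leave (S)-4. No new intermediate arises on this path.

**Further compounds**

F1 | step 4 | (2S,3S)-2-(3,4-dimethoxyphenyl)-3-methyl-4-methylideneoxolane | COc1ccc([C@H]2OCC(=C)[C@@H]2C)cc1OC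
F2 | step 4 | [(3S,4S,5S)-5-(3,4-dimethoxyphenyl)-4-methyloxolan-3-yl]methanol | COc1ccc([C@H]2OC[C@H](CO)[C@@H]2C)cc1OC
F3 | step 4 | (3R,4S,5S)-5-(3,4-dimethoxyphenyl)-4-methyloxolane-3-carbaldehyde | COc1ccc([C@H]2OC[C@H](C=O)[C@@H]2C)cc1OC
F4 | step 5 | isopinocampheyl(alkyl)borane adduct across C4=C7′ of 8 (boron on C7′, isopinocampheyl from (+)-α-pinene) | COc1ccc([C@H]2OC[C@H]([C@@H](B[C@@H]5C[C@@H]6C[C@H]([C@H]5C)C6(C)C)c3ccc(OC)c(OC)c3)[C@@H]2C)cc1OC
F0 | step 2 | none | none
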